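The flask holds 3.00 M of substrate in all, against 1.65 M of coupling partner and 32 mM of free catalyst, and you need two orders early in the run.

| flask | left-handed substrate | right-handed substrate | coupling partner | free catalyst | remark |
|---|---|---|---|---|---|
| Thursday's | 1.5 M | 1.5 M | 1.1 M | 32 mM | run made earlier |
| flask | 1.5 M | 1.5 M | 1.65 M | 32 mM |  |

Thursday's run (percent of the left-handed substrate and right-handed substrate together charged): time / h: left-handed product / % = 2.50: 18.5; 5.00: 23.9; 8.00: 28.0; 10.0: 30.3; 12.0: 28.3

(scatter of a reading: 1 percentage point)

- free catalyst is single-handed; left-handed substrate and right-handed substrate are mirror images of each other, charged as a racemate, each of them at the stated concentration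
- what is bound to the catalyst counts as converted
- no earlier run changes the charge of free catalyst; that part of a forecast is a guess
- no earlier run changes the charge of coupling partner; that part of a forecast is a guess

* apparent order in coupling partner when 5.0 % of the left-handed substrate and right-handed substrate together are converted (percent change of the rate of making left-handed product for one percent more coupling partner charged)
* apparent order in free catalyst when 5.0 % of the left-handed substrate and right-handed substrate together are converted (percent change of the rate of making left-handed product for one percent more free catalyst charged)

Read Thursday's run as a ladder, rung by rung. Over its first 2.50 h, one left-handed product appeared per catalyst every 8.65 min on average. At that average pace, left-handed product reaches the percentage you are looking at after about 0.676 h, an estimate carried over from Thursday's run. The rung above it is a fade: from the first interval to the second, Thursday's pace fell 3.43-fold, while mean c(coupling partner), reckoned from left-handed product, fell 1.77-fold. So, on these scattered readings of Thursday's run, something else weakens too, but over hours, and your look, on that estimate, comes earlier.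

My reckoning treats the partner's loss at the look as the small correction. In this flask, 5.0 % conversion uses about 0.150 M of coupling partner, somewhat less because bound catalyst counts as converted, and the whole catalyst charge equals 1.07 % conversion. At equal conversion, one percent more partner charged is therefore more than one percent more present. The stretch factor, charge over charge minus the partner used at the look, is 1.10; on Thursday's charge it is 1.16. Multiply it by the order on c(coupling partner) present: a strictly first-order rate gives 1.10, but Thursday's run, at one charge of coupling partner, does not give that order, so this stays conditional.

The forecast gives 0.85 for coupling partner, below my conditional figure, on this ground: “Partial saturation could lower the coupling-partner order”. For free catalyst it gives 1.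

The flask gives 0.71 for coupling partner and 0.97 for free catalyst.

    free catalyst + left-handed substrate ⇌ catalyst intermediate A (K = 6.40 L mol⁻¹, k = 0.0164 L mol⁻¹ s⁻¹)
    2 free catalyst ⇌ resting dimer, settled at all times (K = 27.5 L mol⁻¹)
    free catalyst → spent catalyst (k = 2.10 × 10⁻⁴ s⁻¹)
    free catalyst + right-handed substrate ⇌ catalyst intermediate B (K = 0.508 L mol⁻¹, k = 0.00857 L mol⁻¹ s⁻¹)
    coupling partner + catalyst intermediate B → free catalyst + right-handed product (k = 0.00235 L mol⁻¹ s⁻¹)
    coupling partner + catalyst intermediate A → free catalyst + left-handed product (k = 0.00489 L mol⁻¹ s⁻¹)

Divided by the stretch factor 1.10, the flask's order reckons to about 0.645 on c(coupling partner) present. In this flask at 1.69 h, catalyst intermediate A falls back at 0.51 times the rate at which it goes on. At 2.00 h in this flask, catalyst intermediate A holds 35.1 % of the catalyst, against 17.5 % free.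

All runs come from a simulation for substances that don't exist; scatter was added.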